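The runs were computed for substances that don't exist, noise included.

**A small charge.** A small charge allows few looks at a flask, so we want to read where it will stop from how its rate behaves. In the east flask, target rises quickly and then falls while substrate disappears. We are asked what stands at 10 h and which remedy to take.

| flask | substrate | reagent | temperature | remark | time |
|---|---|---|---|---|---|
| east | 0.80 M | 1.04 M | 35 °C | the very flask that is asked about, followed so far |  |
| south-west | 1.2 M | 1.04 M | 20 °C | run made earlier |  |
| flask | 0.80 M | 1.04 M | 35 °C |  | 10 h |

| run | time / h | target / % | substrate / % |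
|---|---|---|---|
| east | 0.833 | 46.8 | 13.0 |
| east | 1.50 | 42.8 | 7.1 |
| east | 3.00 | 27.2 | 2.5 |
| east | 5.00 | 17.2 | 1.4 |
| east | 10.0 | 13.2 | 0.3 |
| south-west | 0.500 | 15.5 | 68.3 |
| south-west | 1.00 | 25.9 | 48.8 |
| south-west | 2.00 | 38.3 | 28.3 |
| south-west | 3.00 | 44.3 | 19.4 |

(readings scatter by 0.3 percentage points)

- larch: at 10 h add substrate, 50.0 % of the amount charged, then wait 5.0 h
- oak: change nothing and wait 5.0 h more
- cedar: at 10 h raise the temperature by 15 K, then wait 5.0 h

- a species is counted by the substrate in it: one idle adduct counts as two
- amounts and yields of target count idle adduct too
- additions leave the volume as it is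
- the analysis behind the earlier runs scatters by 0.3 percentage points, standard deviation
- on the list of suspects stand: substrate -> target; substrate <-> intermediate A; reagent + intermediate A <-> intermediate B; substrate + target <-> idle adduct; target <-> isomer of the product
- in an amount of target, one idle adduct counts as one target

* target, in percent of the substrate first charged, at 10 h
* the remedy with the largest gain of target, or "none" below 2 percentage points (larch / oak / cedar / none)
* target present, in percent of the substrate first charged, after larch
* target present, in percent of the substrate first charged, after cedar

**The rate.** In the east run, target falls, as a fraction of the charge, at 0.104 h⁻¹ between 1.50 h and 3.00 h. Between 5.00 h and 10.0 h it falls at 0.00800 h⁻¹. So the rate dropped by a factor 13.0. Thinner target gives a factor 2.30, the ratio of the mean readings over the two spans. The rate thus fell more than the target did, and a further factor 5.65 remains. We read that as isomer returning to target, so the accumulated slowing ends in a balance with target still present, which is thermodynamic control.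

**Balance ratio.** We carry one number, the balance ratio Q: what is neither target nor substrate, per unit of target, at the end of the east run. It reads 6.55. Our own reckoning follows from it. On it, oak gains nothing. Larch's extra substrate has 5.0 h to run, less than the 10.0 h behind Q, so we do not reckon larch by Q. Cedar changes Q itself, and the south-west run, still rising at its last reading, shows no balance, so we leave cedar open.

**The forecast.** It gives 13.2 % now, 21.5 % after larch and 15.5 % after cedar, and it chooses larch. On cedar it says: “The temperature dependence is unmeasured.”

**The flask.** Target stands at 12.8 %. Larch ends at 20.9 % and cedar at 40.8 %. The gains are 8.1 percentage points for larch, −0.66 points for oak and 28 points for cedar, so the remedy is cedar.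

    substrate → target (k = 0.0330 min⁻¹, Ea = 83.0 kJ mol⁻¹)
    substrate ⇌ intermediate A (K = 0.910, k = 0.0110 min⁻¹, Ea = 85.0 kJ mol⁻¹, ΔH = 6.00 kJ mol⁻¹)
    reagent + intermediate A ⇌ intermediate B (K = 1.00 M⁻¹, k = 0.0620 M⁻¹ min⁻¹, Ea = 60.0 kJ mol⁻¹, ΔH = −18.0 kJ mol⁻¹)
    substrate + target ⇌ idle adduct, settled at all times (K = 3.20 M⁻¹, ΔH = 2.00 kJ mol⁻¹)
    target ⇌ isomer of the product (K = 7.40, k = 0.0120 min⁻¹, Ea = 95.0 kJ mol⁻¹, ΔH = −90.0 kJ mol⁻¹)
    (constants at 35 °C)

**Why cedar.** The flask holds little target at 10 h because of the reaction of target to isomer of the product, both ways: a run without it holds 96.1 % instead of 12.8 %. Taken as a balance, cedar's target means a ratio of 1.45, far below Q. Part of the reason is the way back from isomer to target: a run with that way shut gives cedar −1.5 points instead of 28 points.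

**A hotter flask.** For the same flask at 60 °C, we let the logarithm of Q move evenly per kelvin through these two ratios. That gives a ratio of 0.530 and so target at 65.4 %. The computed flask holds 65.4 %.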